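**Overview**

- Retrosynthesis: after removal of twenty benzyl ethers and one aryl bromine, the trimer is cut at its two interflavan bonds. These are C4 (ring C) of the upper epigallocatechin to C8 (ring A) of the central gallate unit, and C4 (ring C) of the central unit to C8 (ring A) of the lower epigallocatechin.
- Enabling feature: the central unit is a 3-O-galloyl epigallocatechin, and it is ambident. Its ring A has a nucleophilic C8–H between C7–O and C8a–O1. Its ring C has a benzylic C4–H that can be oxidised to a leaving group, whose loss gives a cation conjugated with O1, O5 and O7. Both new bonds therefore meet at one unit that already carries the ester on O3.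
- Forward order: no ring is made, since all flavan and aryl rings are bought. One pentabenzyl ether of epigallocatechin serves all three units: it is benzylated further for the upper and lower units and esterified with tribenzylgallic acid for the centre. One flask then joins upper unit to centre (C4–O ionised by BF3·OEt2, the upper unit blocked at C8 by bromine) and afterwards centre to lower unit (C4–S ionised by AgBF4). Hydrogenolysis finishes the route.
- Stereochemistry: C2 and C3 of all three units (2R,3R, 2,3-cis) come from (−)-epigallocatechin. The two new C4 centres arise by arene attack on planar C4 cations anti to the α oxygen substituent at C3, giving 3,4-trans (4β) twice.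

Key step: step 8

Remark: (−)-epigallocatechin is taken to be bought as the single (2R,3R) enantiomer. The gallate is put on by esterification of the pentabenzyl ether, so the ester never meets phenoxides or carbonate base. The 4β configuration drawn for the C4–O and C4–S leaving groups is the expected one, but it has no bearing on the outcome because both groups depart by ionisation. EGC stands for (−)-epigallocatechin and EGCG for (−)-epigallocatechin 3-O-gallate.

**Route**

Step 1
Reactants: 1 (−)-epigallocatechin (EGC, 2R,3R); 2 benzyl bromide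
Product: 3 5,7,3',4',5'-penta-O-benzyl-EGC (2R,3R; 3-OH free)
Conditions: BnBr (5.5 equiv), K2CO3 (6 equiv), DMF, 0 °C to rt, argon
Reagents that add atoms: benzyl bromide (2), BrCc1ccccc1
Why: Williamson etherification under carbonate conditions should alkylate only the five phenols, because K2CO3 does not deprotonate the secondary 3-OH and exclusion of oxygen protects the pyrogallol ring B; C2 and C3 are not touched.

Step 2
Reactants: 3 5,7,3',4',5'-penta-O-benzyl-EGC; 2 benzyl bromide
Product: 4 3,5,7,3',4',5'-hexa-O-benzyl-EGC (2R,3R)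
Conditions: NaH (1.3 equiv), BnBr (1.3 equiv), DMF, 0 °C to rt
Reagents that add atoms: benzyl bromide (2), BrCc1ccccc1
Why: Williamson ether synthesis on the sodium alkoxide of the 3-OH should proceed cleanly, and with every phenol already etherified there is no ring-opening (quinone methide) path to C2 epimerisation, so the 2R,3R configuration is kept.

Step 3
Reactants: 4 3,5,7,3',4',5'-hexa-O-benzyl-EGC
Product: 5 8-bromo-3,5,7,3',4',5'-hexa-O-benzyl-EGC (2R,3R)
Conditions: N-bromosuccinimide (1.0 equiv), CH2Cl2, −78 to −40 °C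
Reagents that add atoms: N-bromosuccinimide, O=C1CCC(=O)N1Br
Why: Electrophilic aromatic bromination should occur on ring A, the trioxygenated and most electron-rich arene, and 5,7-di-O-benzyl flavans are known to take a single bromine at C8 rather than C6 with N-bromosuccinimide at low temperature; no stereocentre is involved.

Step 4
Reactants: 5 8-bromo-3,5,7,3',4',5'-hexa-O-benzyl-EGC; 6 2-ethoxyethanol
Product: 7 8-bromo-4β-(2-ethoxyethoxy)-3,5,7,3',4',5'-hexa-O-benzyl-EGC (2,3-cis-3,4-trans; C2 and C3 as in 1)
Conditions: DDQ (2 equiv), 2-ethoxyethanol (5 equiv), CH2Cl2, rt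
Reagents that add atoms: 2-ethoxyethanol (6), CCOCCO
Why: DDQ benzylic oxidation (oxidative C–H etherification) should abstract hydride from C4 to give a cation delocalised onto O1, O5 and O7, which the alcohol captures on the β face, anti to the pseudoaxial 3-O-benzyl group, so the new C4 centre is 4β.

Step 5
Reactants: 3 5,7,3',4',5'-penta-O-benzyl-EGC; 8 3,4,5-tris(benzyloxy)benzoic acid
Product: 9 octa-O-benzyl-EGCG, that is 5,7,3',4',5'-penta-O-benzyl-EGC 3-O-(3,4,5-tri-O-benzylgallate) (2R,3R)
Conditions: N,N'-dicyclohexylcarbodiimide (1.5 equiv), 4-dimethylaminopyridine (0.3 equiv), CH2Cl2, 0 °C to rt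
Reagents that add atoms: 3,4,5-tris(benzyloxy)benzoic acid (8), OC(=O)c1cc(OCc2ccccc2)c(OCc2ccccc2)c(OCc2ccccc2)c1
Why: Steglich esterification should acylate the single free hydroxyl of 3 through the acylpyridinium ion, which is reactive enough for the hindered axial 3-OH of a 2,3-cis flavan; the C3–O bond is not broken, so C3 keeps its configuration, and the neutral conditions cannot open ring C or epimerise C2.

Step 6
Reactants: 9 octa-O-benzyl-EGCG; 6 2-ethoxyethanol
Product: 10 4β-(2-ethoxyethoxy)-octa-O-benzyl-EGCG (2,3-cis-3,4-trans)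
Conditions: DDQ (2.5 equiv), 2-ethoxyethanol (5 equiv), CH2Cl2, rt
Reagents that add atoms: 2-ethoxyethanol (6), CCOCCO
Why: This is the DDQ benzylic oxidation of step 4, a reaction type also known for 3-O-acyl flavans; the ester slows hydride loss somewhat, but its carbonyl can bridge the C4 cation on the α face, so the alcohol should enter from the β face and give the 3,4-trans ether.

Step 7
Reactants: 10 4β-(2-ethoxyethoxy)-octa-O-benzyl-EGCG; 11 2,6-dimethylbenzenethiol
Product: 12 4β-(2,6-dimethylphenylthio)-octa-O-benzyl-EGCG (C8–H free; 2,3-cis-3,4-trans)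
Conditions: 2,6-dimethylbenzenethiol (5 equiv), BF3·OEt2 (1.2 equiv), CH2Cl2, −78 °C
Reagents that add atoms: 2,6-dimethylbenzenethiol (11), Cc1cccc(C)c1S
Why: Lewis-acid-promoted SN1 exchange of the acetal-type ether for a thioether should work because BF3 ionises the C4–O bond and the soft thiol, present in excess, captures the cation faster than C8 of a second molecule can; attack anti to the 3-O-galloyl group gives the 4β sulfide, which BF3 does not ionise at low temperature.

Step 8
Reactants: 7 8-bromo-4β-(2-ethoxyethoxy)-hexa-O-benzyl-EGC; 12 4β-(2,6-dimethylphenylthio)-octa-O-benzyl-EGCG; 4 3,5,7,3',4',5'-hexa-O-benzyl-EGC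
Product: 14 bromine-capped icosa-O-benzyl trimer [8-bromo-hexa-O-benzyl-EGC-(4β→8)-octa-O-benzyl-EGCG-(4β→8)-hexa-O-benzyl-EGC], via bromine-capped dimer sulfide 13 (not isolated)
Conditions: 7 (1.0 equiv), 12 (1.1 equiv), BF3·OEt2 (1 equiv), CH2Cl2, −78 to −40 °C; then 4 (3 equiv), AgBF4 (2 equiv, added in toluene), −78 to −20 °C
Reagents that add atoms: none
Why: In the first stage the hard Lewis acid BF3·OEt2 ionises only the C4–O bond of 7 to a benzylic cation delocalised onto O1, O5 and O7 of ring A, and the one activated aromatic C–H open to it, C8 of sulfide 12, adds in an intermolecular Friedel–Crafts alkylation while the C4–S bond of 12 stays intact at low temperature, giving 13. In the second stage AgBF4 removes the arylthio group of 13 irreversibly as the silver thiolate and the new C4 cation is taken by C8 of 4, used in excess; cation intercepted by the 2-ethoxyethanol released earlier only re-forms a C4–O ether, which the BF3 still in the flask ionises again. The closest known reaction type is the Lewis-acid-promoted SN1 arylation of flavan C4 electrophiles by C8 of a second flavan, with oxygen and sulfur leaving groups activated orthogonally and a halogen blocking C8, here run as two consecutive activations in one flask. Neither event is a cyclisation; each is an intermolecular substitution on an arene. Each new stereocentre (C4 of the upper unit, then C4 of the central unit) is set by approach of the arene to the planar cation on the β face, anti to the pseudoaxial α oxygen substituent at C3, a benzyl ether in the first stage and in the second the galloyl ester, whose carbonyl can also bridge the cation on the α face, so both junctions should be 3,4-trans (4β). The step needs leaving-group chemoselectivity, supplied by pairing hard BF3 with C–O and thiophilic monovalent silver with C–S; it needs freedom from self-condensation of 7, ensured by the C8 bromine; and it needs C8-over-C6 regioselectivity, which follows from C8 being the more nucleophilic position of 5,7-di-O-benzyl flavans while C6 sits between two benzyloxy groups.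

Step 9
Reactants: 14 bromine-capped icosa-O-benzyl trimer
Product: 15 epigallocatechin-(4β→8)-epigallocatechin 3-O-gallate-(4β→8)-epigallocatechin (target)
Conditions: H2 (1 atm), Pd(OH)2 on carbon, Et3N (1.5 equiv), THF/MeOH/H2O, rt
Reagents that add atoms: none
Why: Heterogeneous catalytic hydrogenolysis should cleave all twenty O-benzyl bonds and the aryl C–Br bond, while triethylamine takes up the HBr so that the acid-labile interflavan bonds and the gallate ester survive; the C–C bonds at C4 and the C2–O1 bonds are not hydrogenolysed under these conditions and no stereocentre is touched.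

**Compound list**

1 | (−)-epigallocatechin (EGC), (2R,3R)-2-(3,4,5-trihydroxyphenyl)chromane-3,5,7-triol | O[C@@H]1Cc2c(O)cc(O)cc2O[C@@H]1c1cc(O)c(O)c(O)c1 | starting material
2 | benzyl bromide | BrCc1ccccc1 | starting material
3 | 5,7,3',4',5'-penta-O-benzyl-EGC (2R,3R, free 3-OH) | O[C@@H]1Cc2c(OCc3ccccc3)cc(OCc3ccccc3)cc2O[C@@H]1c1cc(OCc2ccccc2)c(OCc2ccccc2)c(OCc2ccccc2)c1 | intermediate
4 | 3,5,7,3',4',5'-hexa-O-benzyl-EGC (2R,3R) | O(Cc1ccccc1)[C@@H]1Cc2c(OCc3ccccc3)cc(OCc3ccccc3)cc2O[C@@H]1c1cc(OCc2ccccc2)c(OCc2ccccc2)c(OCc2ccccc2)c1 | intermediate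
5 | 8-bromo-3,5,7,3',4',5'-hexa-O-benzyl-EGC (2R,3R) | O(Cc1ccccc1)[C@@H]1Cc2c(OCc3ccccc3)cc(OCc3ccccc3)c(Br)c2O[C@@H]1c1cc(OCc2ccccc2)c(OCc2ccccc2)c(OCc2ccccc2)c1 | intermediate
6 | 2-ethoxyethanol | CCOCCO | starting material
7 | 8-bromo-4β-(2-ethoxyethoxy)-3,5,7,3',4',5'-hexa-O-benzyl-EGC (2,3-cis-3,4-trans) | CCOCCO[C@H]1c2c(OCc3ccccc3)cc(OCc3ccccc3)c(Br)c2O[C@H](c2cc(OCc3ccccc3)c(OCc3ccccc3)c(OCc3ccccc3)c2)[C@@H]1OCc1ccccc1 | intermediate
8 | 3,4,5-tris(benzyloxy)benzoic acid (tri-O-benzylgallic acid) | OC(=O)c1cc(OCc2ccccc2)c(OCc2ccccc2)c(OCc2ccccc2)c1 | starting material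
9 | octa-O-benzyl-EGCG (2R,3R) | O=C(O[C@@H]1Cc2c(OCc3ccccc3)cc(OCc3ccccc3)cc2O[C@@H]1c1cc(OCc2ccccc2)c(OCc2ccccc2)c(OCc2ccccc2)c1)c1cc(OCc2ccccc2)c(OCc2ccccc2)c(OCc2ccccc2)c1 | intermediate
10 | 4β-(2-ethoxyethoxy)-octa-O-benzyl-EGCG (2,3-cis-3,4-trans) | O=C(O[C@@H]1[C@@H](OCCOCC)c2c(OCc3ccccc3)cc(OCc3ccccc3)cc2O[C@@H]1c1cc(OCc2ccccc2)c(OCc2ccccc2)c(OCc2ccccc2)c1)c1cc(OCc2ccccc2)c(OCc2ccccc2)c(OCc2ccccc2)c1 | intermediate
11 | 2,6-dimethylbenzenethiol | Cc1cccc(C)c1S | starting material
12 | 4β-(2,6-dimethylphenylthio)-octa-O-benzyl-EGCG (C8–H free, 2,3-cis-3,4-trans) | O=C(O[C@@H]1[C@@H](Sc2c(C)cccc2C)c2c(OCc3ccccc3)cc(OCc3ccccc3)cc2O[C@@H]1c1cc(OCc2ccccc2)c(OCc2ccccc2)c(OCc2ccccc2)c1)c1cc(OCc2ccccc2)c(OCc2ccccc2)c(OCc2ccccc2)c1 | intermediate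
13 | bromine-capped dimer sulfide, 8-bromo-hexa-O-benzyl-EGC-(4β→8)-[4β-(2,6-dimethylphenylthio)-octa-O-benzyl-EGCG], formed and consumed in the flask of step 8 | O=C(O[C@@H]1[C@@H](Sc2c(C)cccc2C)c2c(OCc3ccccc3)cc(OCc3ccccc3)c([C@H]3c4c(OCc5ccccc5)cc(OCc5ccccc5)c(Br)c4O[C@H](c4cc(OCc5ccccc5)c(OCc5ccccc5)c(OCc5ccccc5)c4)[C@@H]3OCc3ccccc3)c2O[C@@H]1c1cc(OCc2ccccc2)c(OCc2ccccc2)c(OCc2ccccc2)c1)c1cc(OCc2ccccc2)c(OCc2ccccc2)c(OCc2ccccc2)c1 | intermediate
14 | bromine-capped icosa-O-benzyl trimer, 8-bromo-hexa-O-benzyl-EGC-(4β→8)-octa-O-benzyl-EGCG-(4β→8)-hexa-O-benzyl-EGC | O=C(O[C@@H]1[C@@H](c2c(OCc3ccccc3)cc(OCc3ccccc3)c3c2O[C@H](c2cc(OCc4ccccc4)c(OCc4ccccc4)c(OCc4ccccc4)c2)[C@H](OCc2ccccc2)C3)c2c(OCc3ccccc3)cc(OCc3ccccc3)c([C@H]3c4c(OCc5ccccc5)cc(OCc5ccccc5)c(Br)c4O[C@H](c4cc(OCc5ccccc5)c(OCc5ccccc5)c(OCc5ccccc5)c4)[C@@H]3OCc3ccccc3)c2O[C@@H]1c1cc(OCc2ccccc2)c(OCc2ccccc2)c(OCc2ccccc2)c1)c1cc(OCc2ccccc2)c(OCc2ccccc2)c(OCc2ccccc2)c1 | intermediate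
15 | epigallocatechin-(4β→8)-epigallocatechin 3-O-gallate-(4β→8)-epigallocatechin | O=C(O[C@@H]1[C@@H](c2c(O)cc(O)c3c2O[C@H](c2cc(O)c(O)c(O)c2)[C@H](O)C3)c2c(O)cc(O)c([C@H]3c4c(O)cc(O)cc4O[C@H](c4cc(O)c(O)c(O)c4)[C@@H]3O)c2O[C@@H]1c1cc(O)c(O)c(O)c1)c1cc(O)c(O)c(O)c1 | target

**Summary**

Total step count: 9 steps.
Longest linear sequence: 6 steps (steps 1, 2, 3, 4, 8 and 9, from 1 to 15). The branch to the central unit (steps 1, 5, 6, 7, 8 and 9) is of equal length, and the lower unit needs only steps 1 and 2 before step 8.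

Steps most likely to fail:

1. Step 8. The hard/soft discrimination may break down in two ways. BF3 may strip the arylthio group prematurely, so that the central unit oligomerises through its own C8. Alternatively, the acid released in the silver stage may fragment or scramble the interflavan bond formed first. In that case the trimer would be built from the lower end in two isolated couplings that need no sulfide. From ether 10 and an excess of nucleophile 4, a catalytic amount of trimethylsilyl triflate in CH2Cl2 at −78 °C should give the protected dimer octa-O-benzyl-EGCG-(4β→8)-hexa-O-benzyl-EGC F1. The excess of 4 suppresses self-condensation of 10, and the only free C8–H of F1 is that of its galloylated unit. Alkylation of this C8 by the bromine-capped ether 7 under BF3·OEt2 at −78 °C would then return to the route at compound 14.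

2. Step 9. Cleavage of twenty benzyl ethers may stall through poisoning of the catalyst by bromide, or the HBr may fragment the interflavan bonds before it is neutralised. The amine may also promote oxidation of the free pyrogallol rings. In that case removal of the halogen would be separated from the debenzylation. From 14, radical hydrodebromination (Bu3SnH, azobisisobutyronitrile, toluene, 90 °C) tolerates the ester and the benzyl ethers and should give the bromine-free icosa-O-benzyl trimer F2. Hydrogenolysis of F2 over Pd(OH)2 on carbon without any base would then return to the route at target 15.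

3. Step 6. Hydride abstraction from C4 next to the electron-withdrawing ester may be so slow that DDQ instead attacks benzyl ethers or over-oxidises C4 to the ketone. In that case oxidation and acylation would be carried out in the opposite order. From pentabenzyl ether 3, whose free 3-OH makes it the best-behaved substrate class for this oxidation, DDQ and 2-ethoxyethanol 6 should give 4β-(2-ethoxyethoxy)-5,7,3',4',5'-penta-O-benzyl-EGC F3. Steglich esterification of its 3-OH with acid 8 (N,N'-dicyclohexylcarbodiimide, 4-dimethylaminopyridine, CH2Cl2) would return to the route at compound 10. Steps 5 and 6 are then not needed.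

**Further compounds**

F1 | step 8 | octa-O-benzyl-EGCG-(4β→8)-hexa-O-benzyl-EGC, protected dimer with free C8–H on the galloylated unit | O=C(O[C@@H]1[C@@H](c2c(OCc3ccccc3)cc(OCc3ccccc3)c3c2O[C@H](c2cc(OCc4ccccc4)c(OCc4ccccc4)c(OCc4ccccc4)c2)[C@H](OCc2ccccc2)C3)c2c(OCc3ccccc3)cc(OCc3ccccc3)cc2O[C@@H]1c1cc(OCc2ccccc2)c(OCc2ccccc2)c(OCc2ccccc2)c1)c1cc(OCc2ccccc2)c(OCc2ccccc2)c(OCc2ccccc2)c1
F2 | step 9 | bromine-free icosa-O-benzyl trimer, hexa-O-benzyl-EGC-(4β→8)-octa-O-benzyl-EGCG-(4β→8)-hexa-O-benzyl-EGC | O=C(O[C@@H]1[C@@H](c2c(OCc3ccccc3)cc(OCc3ccccc3)c3c2O[C@H](c2cc(OCc4ccccc4)c(OCc4ccccc4)c(OCc4ccccc4)c2)[C@H](OCc2ccccc2)C3)c2c(OCc3ccccc3)cc(OCc3ccccc3)c([C@H]3c4c(OCc5ccccc5)cc(OCc5ccccc5)cc4O[C@H](c4cc(OCc5ccccc5)c(OCc5ccccc5)c(OCc5ccccc5)c4)[C@@H]3OCc3ccccc3)c2O[C@@H]1c1cc(OCc2ccccc2)c(OCc2ccccc2)c(OCc2ccccc2)c1)c1cc(OCc2ccccc2)c(OCc2ccccc2)c(OCc2ccccc2)c1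
F3 | step 6 | 4β-(2-ethoxyethoxy)-5,7,3',4',5'-penta-O-benzyl-EGC (free 3-OH, 2,3-cis-3,4-trans) | CCOCCO[C@H]1c2c(OCc3ccccc3)cc(OCc3ccccc3)cc2O[C@H](c2cc(OCc3ccccc3)c(OCc3ccccc3)c(OCc3ccccc3)c2)[C@@H]1O
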